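**Retrosynthetic overview**

1. Chrotacumine D ⇒ (O-debenzylation; C3–O acylation with 3,4-dimethoxybenzoyl chloride; N-Boc to N-Me) cis-(3S,4R)-4-(chromon-8-yl)piperidin-3-ol ⇒ (asymmetric transfer hydrogenation with dynamic kinetic resolution, both stereocentres at once) racemic 4-(chromon-8-yl)-3-oxopiperidine.
2. Key disconnection: 4-aryl-3-oxopiperidine ⇒ N-Boc-3-oxopyrrolidine + (chromon-8-yl)diazomethane. The aryl-bearing carbon C4 is inserted into the C(=O)–CH2 bond of the five-membered ring, a one-carbon ring expansion that also makes the C8–C4 bond and leaves the oxygen on C3.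
3. Enabling feature: piperidine C4 is a benzylic methine between chromone C8 and the oxygen-bearing C3, so the array C8(aryl)–C4H–C3(O) is an α-aryl ketone in disguise. C2, on the other side of C3, is bound to nitrogen and, as the carbamate, is the poorer migrating group.
4. Diazo precursor: noreugenin ⇒ 5,7-di-O-benzyl ether ⇒ C8 bromide ⇒ C8 aldehyde ⇒ N-tosylhydrazone.
5. Ring order: rings A and C of the chromone come intact with noreugenin and the dimethoxyphenyl ring with the acid chloride; the piperidine is the only ring made, from the pyrrolidinone, in step 5.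

Key step: step 5

Assumption (remark on the chemistry): the (R,R) antipode of the transfer-hydrogenation catalyst in step 6 is assigned to the (3S) carbinol by analogy with the aryl ketone model, the aryl-bearing α-carbon taking the place of the aryl group; the sense must be confirmed on the first run, and the (S,S) catalyst is used if it proves opposite.

**Route**

Step 1
Reactants: 1 5,7-dihydroxy-2-methyl-4H-chromen-4-one (noreugenin)
Product: 2 5,7-bis(benzyloxy)-2-methyl-4H-chromen-4-one
Conditions: BnBr (2.5 equiv), K2CO3, DMF, 80 °C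
Reagents that add atoms: benzyl bromide, BrCc1ccccc1
Why: Williamson ether synthesis in which both phenoxides, including the hydrogen-bonded 5-OH at 80 °C, are benzylated, benzyl being chosen because it survives every later step and is removed at the end without touching the ester or the methyl ethers.

Step 2
Reactants: 2 5,7-bis(benzyloxy)-2-methyl-4H-chromen-4-one
Product: 3 5,7-bis(benzyloxy)-8-bromo-2-methyl-4H-chromen-4-one
Conditions: NBS (1.05 equiv), MeCN, 0 °C → rt
Reagents that add atoms: N-bromosuccinimide, O=C1CCC(=O)N1Br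
Why: Electrophilic aromatic bromination, which in 5,7-dialkoxychromones with the 5-oxygen alkylated is expected at C8 of ring A (ortho to the 7-alkoxy group, para to the 5-alkoxy group and less hindered than C6 between two benzyloxy groups), as in the halogenation of 5,7-dialkoxyflavones.

Step 3
Reactants: 3 5,7-bis(benzyloxy)-8-bromo-2-methyl-4H-chromen-4-one
Product: 4 5,7-bis(benzyloxy)-2-methyl-4-oxo-4H-chromene-8-carbaldehyde
Conditions: Pd(OAc)2 (2 mol %), n-BuPAd2 (6 mol %), TMEDA, CO/H2 (1:1, 5 bar), toluene, 100 °C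
Reagents that add atoms: carbon monoxide, [C-]#[O+]
Why: Palladium-catalysed reductive carbonylation (formylation with synthesis gas), in which zerovalent palladium adds oxidatively into the C8–Br bond, CO inserts and the acyl complex is cleaved by hydrogen, the CO atmosphere keeping the benzyl ethers intact.

Step 4
Reactants: 4 5,7-bis(benzyloxy)-2-methyl-4-oxo-4H-chromene-8-carbaldehyde
Product: 5 N'-{(E)-[5,7-bis(benzyloxy)-2-methyl-4-oxo-4H-chromen-8-yl]methylidene}-4-methylbenzenesulfonohydrazide
Conditions: TsNHNH2 (1.05 equiv), MeOH/THF, rt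
Reagents that add atoms: 4-methylbenzenesulfonohydrazide, Cc1ccc(cc1)S(=O)(=O)NN
Why: Condensation of the aldehyde with the sulfonyl hydrazide gives the bench-stable N-tosylhydrazone, the aldehyde reacting far faster than C2 of the pyranone.

Step 5
Reactants: 5 N'-{(E)-[5,7-bis(benzyloxy)-2-methyl-4-oxo-4H-chromen-8-yl]methylidene}-4-methylbenzenesulfonohydrazide; 6 tert-butyl 3-oxopyrrolidine-1-carboxylate
Product: 9 tert-butyl (4RS)-4-[5,7-bis(benzyloxy)-2-methyl-4-oxo-4H-chromen-8-yl]-3-oxopiperidine-1-carboxylate, via tosylhydrazone sodium salt 7 (not isolated), via 8-(diazomethyl)chromone 8 (not isolated)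
Conditions: NaH (1.0 equiv), THF, 0 °C, evaporate; BnEt3NCl (10 mol %), toluene, 45 °C, filter cold under argon; add to 6 (2 equiv), Sc(OTf)3 (20 mol %), toluene, −78 → −20 °C
Reagents that add atoms: none
Why: Deprotonation of 5 and gentle warming under phase-transfer catalysis expel sulfinate (Bamford–Stevens) to give aryldiazomethane 8, whose nucleophilic carbon adds to the Sc(OTf)3-activated C3 carbonyl of 6; in the diazonium alkoxide so formed the ring bond C3–C4 antiperiplanar to the C–N2 bond migrates to the benzylic carbon as N2 leaves, so the chromone-bearing carbon ends up between the carbonyl and the ring methylene. The closest known reaction type is the Sc(OTf)3-catalysed homologation of cycloalkanones and oxo-azacycles with aryldiazomethanes, a Tiffeneau–Demjanov-type diazoalkane–carbonyl ring expansion. No ring is closed by cyclisation: the six-membered ring arises by a 1,2-alkyl shift that enlarges the five-membered ring by the one exocyclic carbon, and the same event makes the C8(chromone)–C4 bond and leaves the oxygen on C3. The one new stereocentre, C4, is formed without control and needs none, because it is the enolisable α-aryl ketone centre that step 6 equilibrates and resolves dynamically. The selectivity needed is regiochemical, migration of the ring CH2 remote from nitrogen and not of the N–CH2, and the carbamate secures it because its inductive pull makes the N-bound methylene the poorer migrating group. Single homologation is favoured because 9 is a more hindered ketone than 6 and 6 is used in excess, and Sc(OTf)3 is used at raised loading because it also binds, reversibly, to the pyranone carbonyl.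

Step 6
Reactants: 9 tert-butyl (4RS)-4-[5,7-bis(benzyloxy)-2-methyl-4-oxo-4H-chromen-8-yl]-3-oxopiperidine-1-carboxylate
Product: 10 tert-butyl (3S,4R)-4-[5,7-bis(benzyloxy)-2-methyl-4-oxo-4H-chromen-8-yl]-3-hydroxypiperidine-1-carboxylate
Conditions: RuCl[(R,R)-TsDPEN](p-cymene) (2 mol %), HCO2H/Et3N (2:3), CH2Cl2, 35 °C
Reagents that add atoms: none
Why: Noyori–Ikariya asymmetric transfer hydrogenation with dynamic kinetic resolution, in which Et3N racemises the benzylic α-keto C4–H through the enol while the chiral ruthenium hydride reduces the (4R) ketone faster and delivers hydride to the carbonyl face opposite the C4 aryl group, so that C3 (S) and C4 (R) are set together in the cis relationship and the electron-rich vinylogous ester carbonyl of the chromone is left alone.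

Step 7
Reactants: 10 tert-butyl (3S,4R)-4-[5,7-bis(benzyloxy)-2-methyl-4-oxo-4H-chromen-8-yl]-3-hydroxypiperidine-1-carboxylate
Product: 12 5,7-bis(benzyloxy)-8-[(3S,4R)-3-hydroxy-1-methylpiperidin-4-yl]-2-methyl-4H-chromen-4-one, via piperidinium trifluoroacetate 11 (not isolated)
Conditions: TFA, CH2Cl2, 0 °C, concentrate; then aq. CH2O, NaBH(OAc)3, ClCH2CH2Cl, rt
Reagents that add atoms: formaldehyde, C=O
Why: Acidolysis of the tert-butyl carbamate followed by reductive amination of formaldehyde with NaBH(OAc)3 installs the N-methyl group without touching either stereocentre, and it is placed before the acylation so that no O-to-N acyl shift can occur in a free 3-acyloxypiperidine.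

Step 8
Reactants: 12 5,7-bis(benzyloxy)-8-[(3S,4R)-3-hydroxy-1-methylpiperidin-4-yl]-2-methyl-4H-chromen-4-one; 13 3,4-dimethoxybenzoyl chloride
Product: 14 (3S,4R)-4-[5,7-bis(benzyloxy)-2-methyl-4-oxo-4H-chromen-8-yl]-1-methylpiperidin-3-yl 3,4-dimethoxybenzoate
Conditions: Et3N, DMAP (0.2 equiv), CH2Cl2, 0 °C → rt
Reagents that add atoms: none
Why: DMAP-catalysed acylation (nucleophilic catalysis) of the only free hydroxyl group, the axial secondary alcohol, proceeds with retention at C3 because the C3–O bond is not broken.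

Step 9
Reactants: 14 (3S,4R)-4-[5,7-bis(benzyloxy)-2-methyl-4-oxo-4H-chromen-8-yl]-1-methylpiperidin-3-yl 3,4-dimethoxybenzoate
Product: 15 chrotacumine D, (3S,4R)-4-(5,7-dihydroxy-2-methyl-4-oxo-4H-chromen-8-yl)-1-methylpiperidin-3-yl 3,4-dimethoxybenzoate
Conditions: H2 (1 atm), Pd(OH)2/C, AcOH (1 equiv), EtOAc/MeOH, rt; NaHCO3 work-up
Reagents that add atoms: none
Why: Catalytic hydrogenolysis of the two aryl benzyl ethers, with the amine protonated by AcOH so that it does not poison the catalyst, should leave the pyranone double bond, the aryl ester, the methyl ethers and both stereocentres untouched.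

**Compound list**

1 | 5,7-dihydroxy-2-methyl-4H-chromen-4-one (noreugenin) | Cc1cc(=O)c2c(O)cc(O)cc2o1 | starting material
2 | 5,7-bis(benzyloxy)-2-methyl-4H-chromen-4-one | Cc1cc(=O)c2c(OCc3ccccc3)cc(OCc3ccccc3)cc2o1 | intermediate
3 | 5,7-bis(benzyloxy)-8-bromo-2-methyl-4H-chromen-4-one | Cc1cc(=O)c2c(OCc3ccccc3)cc(OCc3ccccc3)c(Br)c2o1 | intermediate
4 | 5,7-bis(benzyloxy)-2-methyl-4-oxo-4H-chromene-8-carbaldehyde | Cc1cc(=O)c2c(OCc3ccccc3)cc(OCc3ccccc3)c(C=O)c2o1 | intermediate
5 | N'-{(E)-[5,7-bis(benzyloxy)-2-methyl-4-oxo-4H-chromen-8-yl]methylidene}-4-methylbenzenesulfonohydrazide | Cc1cc(=O)c2c(OCc3ccccc3)cc(OCc3ccccc3)c(/C=N/NS(=O)(=O)c3ccc(C)cc3)c2o1 | intermediate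
6 | tert-butyl 3-oxopyrrolidine-1-carboxylate | CC(C)(C)OC(=O)N1CCC(=O)C1 | starting material
7 | sodium salt of tosylhydrazone 5 | Cc1cc(=O)c2c(OCc3ccccc3)cc(OCc3ccccc3)c(/C=N/[N-]S(=O)(=O)c3ccc(C)cc3)c2o1.[Na+] | intermediate (not isolated)
8 | 5,7-bis(benzyloxy)-8-(diazomethyl)-2-methyl-4H-chromen-4-one | Cc1cc(=O)c2c(OCc3ccccc3)cc(OCc3ccccc3)c(C=[N+]=[N-])c2o1 | intermediate (not isolated)
9 | tert-butyl (4RS)-4-[5,7-bis(benzyloxy)-2-methyl-4-oxo-4H-chromen-8-yl]-3-oxopiperidine-1-carboxylate (racemic, C4 labile) | Cc1cc(=O)c2c(OCc3ccccc3)cc(OCc3ccccc3)c(C3CCN(C(=O)OC(C)(C)C)CC3=O)c2o1 | intermediate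
10 | tert-butyl (3S,4R)-4-[5,7-bis(benzyloxy)-2-methyl-4-oxo-4H-chromen-8-yl]-3-hydroxypiperidine-1-carboxylate | O[C@@H]2CN(C(=O)OC(C)(C)C)CC[C@@H]2c2c(OCc3ccccc3)cc(OCc3ccccc3)c3c(=O)cc(C)oc23 | intermediate
11 | (3S,4R)-4-[5,7-bis(benzyloxy)-2-methyl-4-oxo-4H-chromen-8-yl]-3-hydroxypiperidin-1-ium trifluoroacetate | O[C@@H]2C[NH2+]CC[C@@H]2c2c(OCc3ccccc3)cc(OCc3ccccc3)c3c(=O)cc(C)oc23.[O-]C(=O)C(F)(F)F | intermediate (not isolated)
12 | 5,7-bis(benzyloxy)-8-[(3S,4R)-3-hydroxy-1-methylpiperidin-4-yl]-2-methyl-4H-chromen-4-one | O[C@@H]2CN(C)CC[C@@H]2c2c(OCc3ccccc3)cc(OCc3ccccc3)c3c(=O)cc(C)oc23 | intermediate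
13 | 3,4-dimethoxybenzoyl chloride | COc1ccc(C(Cl)=O)cc1OC | starting material
14 | (3S,4R)-4-[5,7-bis(benzyloxy)-2-methyl-4-oxo-4H-chromen-8-yl]-1-methylpiperidin-3-yl 3,4-dimethoxybenzoate | COc1ccc(C(=O)O[C@@H]2CN(C)CC[C@@H]2c2c(OCc3ccccc3)cc(OCc3ccccc3)c3c(=O)cc(C)oc23)cc1OC | intermediate
15 | chrotacumine D | COc1ccc(C(=O)O[C@@H]2CN(C)CC[C@@H]2c2c(O)cc(O)c3c(=O)cc(C)oc23)cc1OC | target

**Step count and risks**

Total step count: 9. Longest linear sequence: 9 steps (1 → 15); 6 and 13 enter as bought materials.

The three steps most likely to fail: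

1. Step 5 (key step). What may go wrong: addition of the doubly ortho-substituted diazo carbon to the ketone is slow, so that azine formation, acid-induced loss of nitrogen from 8 or sequestration of Sc(OTf)3 by the pyranone carbonyl outrun the homologation; migration of the N-bound methylene would in addition give the 3-aryl-4-oxo isomer. Fallback (the same ring enlargement, done stepwise through an epoxide): it sets out from bromide 3 and ketone 6 and comes back to the route at 9. Boron–Wittig olefination of 6 with bis(4,4,5,5-tetramethyl-1,3,2-dioxaborolan-2-yl)methane and lithium 2,2,6,6-tetramethylpiperidide (THF, −78 °C → rt) should give tert-butyl 3-[(4,4,5,5-tetramethyl-1,3,2-dioxaborolan-2-yl)methylidene]pyrrolidine-1-carboxylate F1. Suzuki–Miyaura coupling of F1 with 3 (PdCl2(dppf), K3PO4, dioxane/H2O, 80 °C) should give tert-butyl 3-{[5,7-bis(benzyloxy)-2-methyl-4-oxo-4H-chromen-8-yl]methylidene}pyrrolidine-1-carboxylate F2. Epoxidation of this electron-rich exocyclic alkene with dimethyldioxirane (acetone, −20 °C) should give tert-butyl 2-[5,7-bis(benzyloxy)-2-methyl-4-oxo-4H-chromen-8-yl]-1-oxa-5-azaspiro[2.4]heptane-5-carboxylate F3. BF3·OEt2 (CH2Cl2, −78 °C) then opens the epoxide at the benzylic carbon, and the semipinacol (Meinwald) 1,2-shift of the ring CH2 delivers 9.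

2. Step 6. What may go wrong: enolisation at C4, slowed by the twisted and bulky aryl group, fails to keep pace with the reduction, so that both ketone enantiomers are reduced and enantiomeric purity is lost; slow conjugate reduction of the pyranone is a second possible drain. Fallback (substrate-controlled reduction, then separation of enantiomers): it sets out from 9 and comes back at 10. LiBH(s-Bu)3 (THF, −78 °C) attacks the carbonyl face opposite the aryl group and should give the racemic cis alcohol tert-butyl (3RS,4SR)-4-[5,7-bis(benzyloxy)-2-methyl-4-oxo-4H-chromen-8-yl]-3-hydroxypiperidine-1-carboxylate F4. Preparative chromatography on a chiral stationary phase (supercritical CO2/MeOH) separates the enantiomers, and the (3S,4R) enantiomer is 10.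

3. Step 3. What may go wrong: oxidative addition into the hindered, electron-rich C8–Br bond is slow and hydrodebromination of the arylpalladium intermediate competes with CO insertion. Fallback (vinylation and oxidative cleavage in place of carbonylation): it sets out from 3 and comes back at 4. Suzuki–Miyaura coupling of 3 with potassium vinyltrifluoroborate, CH2=CHBF3K (PdCl2(dppf), Cs2CO3, THF/H2O, 80 °C) should give 5,7-bis(benzyloxy)-8-ethenyl-2-methyl-4H-chromen-4-one F5. Lemieux–Johnson cleavage (OsO4 cat., NaIO4, 2,6-lutidine, dioxane/H2O, rt) of the styrene-type double bond, which is far more electron-rich than the pyranone double bond, then gives aldehyde 4.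

**Further compounds**

F1 | step 5 | tert-butyl 3-[(4,4,5,5-tetramethyl-1,3,2-dioxaborolan-2-yl)methylidene]pyrrolidine-1-carboxylate (E/Z mixture) | CC(C)(C)OC(=O)N1CCC(=CB2OC(C)(C)C(C)(C)O2)C1
F2 | step 5 | tert-butyl 3-{[5,7-bis(benzyloxy)-2-methyl-4-oxo-4H-chromen-8-yl]methylidene}pyrrolidine-1-carboxylate (E/Z mixture) | Cc1cc(=O)c2c(OCc3ccccc3)cc(OCc3ccccc3)c(C=C3CCN(C(=O)OC(C)(C)C)C3)c2o1
F3 | step 5 | tert-butyl 2-[5,7-bis(benzyloxy)-2-methyl-4-oxo-4H-chromen-8-yl]-1-oxa-5-azaspiro[2.4]heptane-5-carboxylate (racemic, mixture of diastereomers) | Cc1cc(=O)c2c(OCc3ccccc3)cc(OCc3ccccc3)c(C3OC34CCN(C(=O)OC(C)(C)C)C4)c2o1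
F4 | step 6 | tert-butyl (3RS,4SR)-4-[5,7-bis(benzyloxy)-2-methyl-4-oxo-4H-chromen-8-yl]-3-hydroxypiperidine-1-carboxylate (racemic cis, both enantiomers shown) | O[C@@H]2CN(C(=O)OC(C)(C)C)CC[C@@H]2c2c(OCc3ccccc3)cc(OCc3ccccc3)c3c(=O)cc(C)oc23.O[C@H]2CN(C(=O)OC(C)(C)C)CC[C@H]2c2c(OCc3ccccc3)cc(OCc3ccccc3)c3c(=O)cc(C)oc23
F5 | step 3 | 5,7-bis(benzyloxy)-8-ethenyl-2-methyl-4H-chromen-4-one | Cc1cc(=O)c2c(OCc3ccccc3)cc(OCc3ccccc3)c(C=C)c2o1
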